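## Retrosynthetic overview

1. Target 14 ⇐ 13 by neutral methanolysis of the two ring-A acetates; 13 ⇐ 11 by oxidation of both aryl C–B bonds to C–O.
2. 11 ⇐ 9 + B2pin2 (10) by twofold C–H borylation of ring B with [Ir(OMe)(cod)]2/dtbpy, forming C3'–B and C5'–B. The plan rests on the substitution pattern: ring B has hydroxyl only at C3' and C5', the two carbons meta to the C1'–C2 bond, and ring A has a substituent on every carbon (O at C5 and C7, prenyl at C6 and C8). Compound 9 therefore offers unhindered aryl C–H bonds only at C3', C4' and C5', and only the C3'/C5' pair can take two boron atoms.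
3. 9 ⇐ 7 by cross-metathesis of two allyl groups with 2-methyl-2-butene; 7 ⇐ 6 by acetylation; 6 ⇐ 4 by two aromatic Claisen shifts; 4 ⇐ 3 ⇐ (2S)-pinocembrin 1 by two successive Mitsunobu O-allylations, each with one molecule of allyl alcohol 2 (7-OH first, then the chelated 5-OH).
4. No ring is formed: rings A, B and C and the S centre at C2 all come from 1. Plain allyl ethers are used because an allyl group reaches C6 and C8 unchanged by any Claisen or Claisen–Cope path. Every step avoids strong base and strong acid, since base epimerises C2 through the ring-opened chalcone and acid cyclises a prenyl group onto a neighbouring phenol.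

Key step: step 6

Assumption: natural (2S)-pinocembrin of high enantiomeric purity is used. C2 is only carried through, never created, so the enantiomeric purity of 14 cannot exceed that of 1 and should be checked by chiral HPLC after steps 3 and 8.

Flavanone = 2-phenylchroman-4-one; every flavanone in the route is S at C2.

## Route

Step 1
Reactants: 1 (2S)-pinocembrin; 2 allyl alcohol
Product: 3 (S)-7-(allyloxy)-5-hydroxyflavanone
Conditions: allyl alcohol (1.05 equiv), PPh3 (1.1 equiv), DIAD (1.1 equiv), THF, 0 °C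
Reagents that add atoms: none
Why: Mitsunobu etherification: the alkoxyphosphonium ion of allyl alcohol is attacked by the more acidic, non-chelated 7-OH, while the 5-OH, held in a hydrogen bond to the C4 carbonyl, stays free when only one equivalent of alcohol is offered, and the neutral conditions leave ring C closed so that C2 stays S.

Step 2
Reactants: 3 (S)-7-(allyloxy)-5-hydroxyflavanone; 2 allyl alcohol
Product: 4 (S)-5,7-bis(allyloxy)flavanone
Conditions: allyl alcohol (2 equiv), PPh3 (2 equiv), DIAD (2 equiv), THF, rt to 40 °C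
Reagents that add atoms: none
Why: Second Mitsunobu etherification, now of the hydrogen-bonded 5-OH of the flavanone, which is O-allylated with excess reagent and mild warming and without any base, so no retro-oxa-Michael opening of ring C can epimerise C2.

Step 3
Reactants: 4 (S)-5,7-bis(allyloxy)flavanone
Product: 6 (S)-6,8-diallyl-5,7-dihydroxyflavanone, via 6-allyl-7-allyloxy-5-hydroxyflavanone 5 (not isolated)
Conditions: Eu(fod)3 (fod = 6,6,7,7,8,8,8-heptafluoro-2,2-dimethyl-3,5-octanedionate; 10 mol %), 1,2-dichlorobenzene, 80 °C, then 180 °C (sealed tube)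
Reagents that add atoms: none
Why: Aromatic Claisen rearrangement run twice ([3,3] shift, then tautomerisation to the phenol): trivalent europium chelated between O5 and the C4 carbonyl lets the 5-O-allyl group move to C6 at 80 °C, the 7-O-allyl group then has C8 as its only free ortho carbon at 180 °C, and because an allyl group is not altered by a Claisen–Cope relay every alternative path also ends at the 6,8-diallyl compound; C2 takes no part.

Step 4
Reactants: 6 (S)-6,8-diallyl-5,7-dihydroxyflavanone
Product: 7 (S)-5,7-diacetoxy-6,8-diallylflavanone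
Conditions: Ac2O, pyridine, DMAP (cat.), CH2Cl2, 0 °C to rt
Reagents that add atoms: acetic anhydride, CC(=O)OC(C)=O
Why: DMAP-catalysed O-acylation caps both phenols, the hydrogen-bonded 5-OH included, with only a weak amine base, whereas an ether protection of that hydroxyl in the presence of two flanking allyl groups would call for a strong base that opens ring C.

Step 5
Reactants: 7 (S)-5,7-diacetoxy-6,8-diallylflavanone; 8 2-methyl-2-butene
Product: 9 (S)-5,7-diacetoxy-6,8-bis(3-methylbut-2-enyl)flavanone
Conditions: second-generation Grubbs catalyst RuCl2(=CHPh)(H2IMes)(PCy3) (5 mol %), 2-methyl-2-butene/CH2Cl2, 40 °C (sealed)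
Reagents that add atoms: none
Why: Olefin cross-metathesis: each monosubstituted allyl alkene exchanges its CH2 terminus for the isopropylidene unit of 2-methyl-2-butene used in large excess, and the trisubstituted prenyl alkenes formed are too hindered to react further.

Step 6
Reactants: 9 (S)-5,7-diacetoxy-6,8-bis(3-methylbut-2-enyl)flavanone; 10 bis(pinacolato)diboron
Product: 11 (S)-5,7-diacetoxy-6,8-bis(3-methylbut-2-enyl)-3',5'-bis(4,4,5,5-tetramethyl-1,3,2-dioxaborolan-2-yl)flavanone
Conditions: [Ir(OMe)(cod)]2 (2.5 mol %), dtbpy (5 mol %), B2pin2 (3 equiv), THF, 65 °C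
Reagents that add atoms: none
Why: [Ir(OMe)(cod)]2 (monovalent iridium), dtbpy and B2pin2 form the tris(boryl) complex (dtbpy)Ir(Bpin)3 of trivalent iridium, which cleaves the least hindered aryl C–H bond by oxidative addition to a pentavalent-iridium aryl hydride, releases Ar–Bpin by reductive elimination and is restored by B2pin2 with loss of pinacolborane. This is the sterically controlled iridium-catalysed C–H borylation of arenes, the closest precedents being the 3,5-diborylation of monosubstituted benzenes and the 5-borylation of 1,3-disubstituted benzenes. No ring is closed and no stereocentre is made; C2 is a spectator under these neutral, aprotic conditions and keeps its S configuration. The selectivity needed is C3'/C5' over every other position: ring A has no C–H bond, C2'–H and C6'–H are shielded by the branched C2 substituent, and once boron sits at C3' the only C–H without an ortho neighbour is C5'–H, so the second boron is steered there. Meta against para in the first borylation is expected to be only near-statistical, so the share that takes boron at C4' stops at one boron and has to be removed by chromatography. The trisubstituted prenyl alkenes, the acetates and the aryl ketone should react far more slowly with the iridium boryl species than unhindered aryl C–H bonds, and the moderate temperature is chosen to keep it so.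

Step 7
Reactants: 11 (S)-5,7-diacetoxy-6,8-bis(3-methylbut-2-enyl)-3',5'-bis(4,4,5,5-tetramethyl-1,3,2-dioxaborolan-2-yl)flavanone
Product: 13 (S)-5,7-diacetoxy-3',5'-dihydroxy-6,8-bis(3-methylbut-2-enyl)flavanone, via 3',5'-bis(pinacolboryloxy) aryl borate 12 (not isolated)
Conditions: N,N-dimethyl-p-toluidine N-oxide (3 equiv), CH2Cl2, rt; aq. NH4Cl work-up
Reagents that add atoms: N,N-dimethyl-p-toluidine N-oxide, Cc1ccc([N+](C)(C)[O-])cc1
Why: ipso-Hydroxylation of aryl boronates with a tertiary amine N-oxide: the oxide oxygen binds boron, the aryl group shifts from boron to oxygen as the amine leaves, and work-up hydrolyses the aryl borate; without base or peroxide the acetates, the prenyl alkenes and C2 are not touched (a peroxide would turn the aryl acetates into peracetic acid, an epoxidising agent for prenyl groups).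

Step 8
Reactants: 13 (S)-5,7-diacetoxy-3',5'-dihydroxy-6,8-bis(3-methylbut-2-enyl)flavanone
Product: 14 (S)-5,7,3',5'-tetrahydroxy-6,8-bis(3-methylbut-2-enyl)flavanone
Conditions: NH4OAc (10 equiv), MeOH/H2O (4:1), rt to 40 °C
Reagents that add atoms: none
Why: Ammonium acetate-promoted transesterification of aryl acetates with methanol at about neutral pH frees the 5- and 7-hydroxyls without the base that epimerises C2 through the chalcone and without the acid that closes chroman rings from ortho-prenyl phenols.

## Compound list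

1 | (2S)-pinocembrin, (S)-5,7-dihydroxyflavanone | O=C1C[C@@H](c2ccccc2)Oc2cc(O)cc(O)c21 | starting material
2 | allyl alcohol (prop-2-en-1-ol) | C=CCO | starting material
3 | (S)-7-(allyloxy)-5-hydroxyflavanone | C=CCOc1cc2c(c(O)c1)C(=O)C[C@@H](c1ccccc1)O2 | intermediate
4 | (S)-5,7-bis(allyloxy)flavanone | C=CCOc1cc2c(c(OCC=C)c1)C(=O)C[C@@H](c1ccccc1)O2 | intermediate
5 | (S)-6-allyl-7-(allyloxy)-5-hydroxyflavanone | C=CCOc1cc2c(c(O)c1CC=C)C(=O)C[C@@H](c1ccccc1)O2 | intermediate (not isolated)
6 | (S)-6,8-diallyl-5,7-dihydroxyflavanone | C=CCc1c(O)c(CC=C)c2c(c1O)C(=O)C[C@@H](c1ccccc1)O2 | intermediate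
7 | (S)-5,7-diacetoxy-6,8-diallylflavanone | C=CCc1c(OC(C)=O)c(CC=C)c2c(c1OC(C)=O)C(=O)C[C@@H](c1ccccc1)O2 | intermediate
8 | 2-methyl-2-butene | CC=C(C)C | starting material
9 | (S)-5,7-diacetoxy-6,8-bis(3-methylbut-2-enyl)flavanone (diacetate of (S)-6,8-diprenylpinocembrin) | CC(C)=CCc1c(OC(C)=O)c(CC=C(C)C)c2c(c1OC(C)=O)C(=O)C[C@@H](c1ccccc1)O2 | intermediate
10 | bis(pinacolato)diboron | CC1(C)OB(B2OC(C)(C)C(C)(C)O2)OC1(C)C | starting material
11 | (S)-5,7-diacetoxy-6,8-bis(3-methylbut-2-enyl)-3',5'-bis(4,4,5,5-tetramethyl-1,3,2-dioxaborolan-2-yl)flavanone | CC(C)=CCc1c(OC(C)=O)c(CC=C(C)C)c2c(c1OC(C)=O)C(=O)C[C@@H](c1cc(B3OC(C)(C)C(C)(C)O3)cc(B3OC(C)(C)C(C)(C)O3)c1)O2 | intermediate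
12 | (S)-5,7-diacetoxy-6,8-bis(3-methylbut-2-enyl)-3',5'-bis(pinacolboryloxy)flavanone (bis aryl borate) | CC(C)=CCc1c(OC(C)=O)c(CC=C(C)C)c2c(c1OC(C)=O)C(=O)C[C@@H](c1cc(OB3OC(C)(C)C(C)(C)O3)cc(OB3OC(C)(C)C(C)(C)O3)c1)O2 | intermediate (not isolated)
13 | (S)-5,7-diacetoxy-3',5'-dihydroxy-6,8-bis(3-methylbut-2-enyl)flavanone | CC(C)=CCc1c(OC(C)=O)c(CC=C(C)C)c2c(c1OC(C)=O)C(=O)C[C@@H](c1cc(O)cc(O)c1)O2 | intermediate
14 | (S)-5,7,3',5'-tetrahydroxy-6,8-bis(3-methylbut-2-enyl)flavanone (CID26213315) | CC(C)=CCc1c(O)c(CC=C(C)C)c2c(c1O)C(=O)C[C@@H](c1cc(O)cc(O)c1)O2 | target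

## Step count and risks

Total steps: 8. Longest linear sequence: 8 steps (1 to 14).

**Step 6 (key step).** What may go wrong: the second borylation stalls, or boron is delivered to the prenyl alkenes (hydroboration by the pinacolborane set free, or vinylic borylation), on top of the built-in loss of the para-borylated share. Fallback: ring B is borylated before any alkene is present and the aryl boronates are carried through the ring-A chemistry; it sets out from 1 and comes back at 14.
- Compound 1 is acetylated (Ac2O, pyridine, DMAP) to (S)-5,7-diacetoxyflavanone F1.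
- Borylation under the conditions of step 6 should give (S)-5,7-diacetoxy-3',5'-bis(pinacolboryl)flavanone F2, because C6–H and C8–H of ring A each lie between two oxygen substituents and should not be attacked.
- NH4OAc in aqueous methanol frees the ring-A phenols to give (S)-5,7-dihydroxy-3',5'-bis(pinacolboryl)flavanone F3.
- Mitsunobu allylation with one equivalent of 2, as in step 1, gives the 7-allyl ether F4.
- A second Mitsunobu allylation with 2, as in step 2, gives the 5,7-bis(allyl ether) F5.
- The two-stage Claisen rearrangement of step 3 leads through the 6-allyl-7-allyloxy-5-hydroxy compound F6 to the 6,8-diallyl-5,7-dihydroxy compound F7.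
- Cross-metathesis with 8 as in step 5 gives the 6,8-diprenyl-5,7-dihydroxy bis(boronate) F8.
- The N-oxide of step 7 converts both C–B bonds through the bis(aryl borate) F9 into the phenols of 14 on aqueous work-up, with no protecting group left to remove.

Aryl pinacol boronates should tolerate the Mitsunobu reactions, the heating and the metathesis.

**Step 3.** What may go wrong: erosion of configuration at C2 by thermal ring-opening to the 2'-hydroxychalcone and re-closure during the 180 °C stage, or addition of a freed phenol to its neighbouring allyl group. Fallback: the two allyl–aryl bonds are made by cross-coupling below 100 °C instead of by sigmatropic shift; it sets out from 1 and comes back at 7.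
- N-Iodosuccinimide (2.1 equiv, DMF, 0 °C) iodinates the two free, doubly activated positions of ring A to give (S)-5,7-dihydroxy-6,8-diiodoflavanone F10.
- Ac2O/pyridine/DMAP gives (S)-5,7-diacetoxy-6,8-diiodoflavanone F11.
- Twofold Stille coupling with allyltributylstannane (Pd(PPh3)4, zerovalent palladium, DMF, 90 °C) gives 7.

**Step 8.** What may go wrong: slow cleavage of the two hindered ring-A acetates at neutral pH, so that forcing conditions bring epimerisation at C2 (base) or cyclisation of a prenyl group onto a phenol (acid). Fallback: no isolable protecting group is used and the phenols are masked in the flask as aryl borates; it sets out from 6 and comes back at 14.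
- Cross-metathesis of 6 with 8 as in step 5 gives (S)-6,8-diprenylpinocembrin F12.
- Pinacolborane (2.2 equiv, THF, rt to 50 °C) converts both phenols into O-boryl ethers with loss of dihydrogen, giving the 5,7-bis(O-pinacolboryl) compound F13.
- The catalyst system of step 6 ([Ir(OMe)(cod)]2, dtbpy, B2pin2) is added to the same flask and should give the 3',5'-diborylated bis(O-pinacolboryl) compound F14.
- The N-oxide of step 7 oxidises both C–B bonds to give the tetrakis(aryl borate) F15, and aqueous work-up hydrolyses all four O–B bonds to 14.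

## Further compounds

F1 | step 6 | (S)-5,7-diacetoxyflavanone | CC(=O)Oc1cc2c(c(OC(C)=O)c1)C(=O)C[C@@H](c1ccccc1)O2
F2 | step 6 | (S)-5,7-diacetoxy-3',5'-bis(pinacolboryl)flavanone | CC(=O)Oc1cc2c(c(OC(C)=O)c1)C(=O)C[C@@H](c1cc(B3OC(C)(C)C(C)(C)O3)cc(B3OC(C)(C)C(C)(C)O3)c1)O2
F3 | step 6 | (S)-5,7-dihydroxy-3',5'-bis(pinacolboryl)flavanone | Oc1cc2c(c(O)c1)C(=O)C[C@@H](c1cc(B3OC(C)(C)C(C)(C)O3)cc(B3OC(C)(C)C(C)(C)O3)c1)O2
F4 | step 6 | (S)-7-(allyloxy)-5-hydroxy-3',5'-bis(pinacolboryl)flavanone | C=CCOc1cc2c(c(O)c1)C(=O)C[C@@H](c1cc(B3OC(C)(C)C(C)(C)O3)cc(B3OC(C)(C)C(C)(C)O3)c1)O2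
F5 | step 6 | (S)-5,7-bis(allyloxy)-3',5'-bis(pinacolboryl)flavanone | C=CCOc1cc2c(c(OCC=C)c1)C(=O)C[C@@H](c1cc(B3OC(C)(C)C(C)(C)O3)cc(B3OC(C)(C)C(C)(C)O3)c1)O2
F6 | step 6 | (S)-6-allyl-7-(allyloxy)-5-hydroxy-3',5'-bis(pinacolboryl)flavanone | C=CCOc1cc2c(c(O)c1CC=C)C(=O)C[C@@H](c1cc(B3OC(C)(C)C(C)(C)O3)cc(B3OC(C)(C)C(C)(C)O3)c1)O2
F7 | step 6 | (S)-6,8-diallyl-5,7-dihydroxy-3',5'-bis(pinacolboryl)flavanone | C=CCc1c(O)c(CC=C)c2c(c1O)C(=O)C[C@@H](c1cc(B3OC(C)(C)C(C)(C)O3)cc(B3OC(C)(C)C(C)(C)O3)c1)O2
F8 | step 6 | (S)-5,7-dihydroxy-6,8-bis(3-methylbut-2-enyl)-3',5'-bis(pinacolboryl)flavanone | CC(C)=CCc1c(O)c(CC=C(C)C)c2c(c1O)C(=O)C[C@@H](c1cc(B3OC(C)(C)C(C)(C)O3)cc(B3OC(C)(C)C(C)(C)O3)c1)O2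
F9 | step 6 | (S)-5,7-dihydroxy-6,8-bis(3-methylbut-2-enyl)-3',5'-bis(pinacolboryloxy)flavanone | CC(C)=CCc1c(O)c(CC=C(C)C)c2c(c1O)C(=O)C[C@@H](c1cc(OB3OC(C)(C)C(C)(C)O3)cc(OB3OC(C)(C)C(C)(C)O3)c1)O2
F10 | step 3 | (S)-5,7-dihydroxy-6,8-diiodoflavanone | Ic1c(O)c(I)c2c(c1O)C(=O)C[C@@H](c1ccccc1)O2
F11 | step 3 | (S)-5,7-diacetoxy-6,8-diiodoflavanone | Ic1c(OC(C)=O)c(I)c2c(c1OC(C)=O)C(=O)C[C@@H](c1ccccc1)O2
F12 | step 8 | (S)-5,7-dihydroxy-6,8-bis(3-methylbut-2-enyl)flavanone | CC(C)=CCc1c(O)c(CC=C(C)C)c2c(c1O)C(=O)C[C@@H](c1ccccc1)O2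
F13 | step 8 | (S)-6,8-bis(3-methylbut-2-enyl)-5,7-bis(pinacolboryloxy)flavanone | CC(C)=CCc1c(OB3OC(C)(C)C(C)(C)O3)c(CC=C(C)C)c2c(c1OB3OC(C)(C)C(C)(C)O3)C(=O)C[C@@H](c1ccccc1)O2
F14 | step 8 | (S)-6,8-bis(3-methylbut-2-enyl)-3',5'-bis(pinacolboryl)-5,7-bis(pinacolboryloxy)flavanone | CC(C)=CCc1c(OB3OC(C)(C)C(C)(C)O3)c(CC=C(C)C)c2c(c1OB3OC(C)(C)C(C)(C)O3)C(=O)C[C@@H](c1cc(B3OC(C)(C)C(C)(C)O3)cc(B3OC(C)(C)C(C)(C)O3)c1)O2
F15 | step 8 | (S)-6,8-bis(3-methylbut-2-enyl)-5,7,3',5'-tetrakis(pinacolboryloxy)flavanone | CC(C)=CCc1c(OB3OC(C)(C)C(C)(C)O3)c(CC=C(C)C)c2c(c1OB3OC(C)(C)C(C)(C)O3)C(=O)C[C@@H](c1cc(OB3OC(C)(C)C(C)(C)O3)cc(OB3OC(C)(C)C(C)(C)O3)c1)O2
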